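The route opens the dioxin (ring B) at one bond, from the oxygen on ring A carbon a6 to C2 of ring C (dibenzofuran numbering). C2 is the only C–H between the C1 ether oxygen and the C3 hydroxyl, and it lies para to the furan-bearing C4a. Oxidising the C3 phenol therefore places charge or spin on C2, within six-membered reach of the a6 hydroxyl. One anodic dehydrogenation forms the last C–O bond and closes ring B without a halogen handle. The precursor is a hexamethylated bis(aryl ether) with only two free phenols. It is built by two fluoride displacements on a symmetrical difluorobenzaldehyde, whose formyl carbon then becomes the a6 hydroxyl.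

Key step: step 12

Labels:
- Ring A is the pentaoxygenated benzene: a1 (O to ring E), a2 (O), a3 (H), a4 (O), a5 (O to C1), a6 (O to C2).
- Ring B is the 1,4-dioxin.
- Rings C and D are the inner and outer benzene rings of the dibenzofuran, numbered C1 to C9b as in dibenzo[b,d]furan.
- Ring E is the pendant 3,5-dioxygenated phenyl.
- The target is achiral, so no stereocentre has to be set.

Assumption: 5-(benzyloxy)resorcinol and 2,6-difluoro-3,5-dimethoxybenzaldehyde are treated as not purchasable, and each is made in one step.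

Step 1
Reactants: 1 phloroglucinol (benzene-1,3,5-triol)
Product: 2 5-(benzyloxy)benzene-1,3-diol
Conditions: 1 (3 equiv), BnBr (1 equiv), K2CO3 (1.1 equiv), DMF, rt to 50 °C
Reagents that add atoms: benzyl bromide, BrCc1ccccc1
Why: Williamson etherification under statistical control, in which the threefold excess of the cheap triol should favour the monoether and the water-soluble excess is washed out.

Step 2
Reactants: 2 5-(benzyloxy)benzene-1,3-diol
Product: 3 1-(benzyloxy)-3,5-bis(methoxymethoxy)benzene
Conditions: NaH (2.4 equiv), MOMCl (2.4 equiv), DMF, 0 °C to rt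
Reagents that add atoms: chloromethyl methyl ether, COCCl
Why: Double O-alkylation of the two equivalent phenoxides installs acetal protecting groups that later direct metalation together and come off under mild acid that spares benzyl and methyl ethers.

Step 3
Reactants: 4 1-fluoro-3,5-dimethoxybenzene
Product: 5 2-bromo-1-fluoro-3,5-dimethoxybenzene
Conditions: NBS (1.0 equiv), MeCN, 0 °C to rt
Reagents that add atoms: N-bromosuccinimide, O=C1CCC(=O)N1Br
Why: Electrophilic aromatic bromination should go para to one methoxy group and ortho to the other, as is usual for 5-substituted 1,3-dimethoxybenzenes, because the site between the two methoxy groups is more crowded.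

Step 4
Reactants: 3 1-(benzyloxy)-3,5-bis(methoxymethoxy)benzene; 5 2-bromo-1-fluoro-3,5-dimethoxybenzene
Product: 8 4-(benzyloxy)-2'-fluoro-4',6'-dimethoxy-2,6-bis(methoxymethoxy)-1,1'-biphenyl, via aryllithium 6 (not isolated), via arylzinc chloride 7 (not isolated)
Conditions: 3, n-BuLi (1.1 equiv), THF, 0 °C; ZnCl2 (1.2 equiv), 0 °C to rt; then 5, Pd2(dba)3 (2 mol %), RuPhos (8 mol %), THF, 70 °C
Reagents that add atoms: none
Why: Directed ortho-metalation at the carbon flanked by both MOM ethers, transmetalation to zinc and Negishi cross-coupling on zerovalent palladium with a bulky dialkylbiarylphosphine, a catalyst type established for tetra-ortho-substituted biaryls that leaves the C–F bond alone.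

Step 5
Reactants: 8 4-(benzyloxy)-2'-fluoro-4',6'-dimethoxy-2,6-bis(methoxymethoxy)-1,1'-biphenyl
Product: 9 4-(benzyloxy)-2'-fluoro-4',6'-dimethoxy-[1,1'-biphenyl]-2,6-diol
Conditions: HCl (1.25 M in MeOH), 45 °C
Reagents that add atoms: none
Why: Acid-catalysed acetal exchange with methanol removes both MOM groups, while aryl benzyl and aryl methyl ethers are inert to dilute acid.

Step 6
Reactants: 9 4-(benzyloxy)-2'-fluoro-4',6'-dimethoxy-[1,1'-biphenyl]-2,6-diol
Product: 10 3-(benzyloxy)-7,9-dimethoxydibenzo[b,d]furan-1-ol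
Conditions: K2CO3 (3 equiv), NMP, 150 °C, argon
Reagents that add atoms: none
Why: Intramolecular nucleophilic aromatic substitution of fluoride, the known furan closure of 2'-fluorobiphenyl-2-ols, helped here by both ring D methoxy groups being meta to the C–F carbon; the two ring C hydroxyls are equivalent, so either one closes to the same product and the other is left as the free C1 hydroxyl.

Step 7
Reactants: 11 3,5-dimethoxybenzaldehyde
Product: 12 2,6-difluoro-3,5-dimethoxybenzaldehyde
Conditions: Selectfluor (2.2 equiv), MeCN, 0 °C to rt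
Reagents that add atoms: Selectfluor, F[N+]12CC[N+](CCl)(CC1)CC2.F[B-](F)(F)F.F[B-](F)(F)F
Why: Electrophilic aromatic fluorination with an N–F reagent should go twice to the two positions next to the formyl group, each ortho to one methoxy and para to the other, as halogenation of 3,5-dimethoxybenzoyl compounds does.

Step 8
Reactants: 12 2,6-difluoro-3,5-dimethoxybenzaldehyde; 13 3,5-dimethoxyphenol
Product: 14 2-(3,5-dimethoxyphenoxy)-6-fluoro-3,5-dimethoxybenzaldehyde
Conditions: 12 (2 equiv), 13 (1 equiv), K2CO3 (1.5 equiv), DMSO, 90 °C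
Reagents that add atoms: none
Why: Nucleophilic aromatic substitution in which the ortho formyl group takes up the charge of the Meisenheimer adduct and the meta fluorine offsets the methoxy donors, while excess 12 and the lower reactivity of the monoether should hold the reaction at one displacement.

Step 9
Reactants: 10 3-(benzyloxy)-7,9-dimethoxydibenzo[b,d]furan-1-ol; 14 2-(3,5-dimethoxyphenoxy)-6-fluoro-3,5-dimethoxybenzaldehyde
Product: 15 2-{[3-(benzyloxy)-7,9-dimethoxydibenzo[b,d]furan-1-yl]oxy}-6-(3,5-dimethoxyphenoxy)-3,5-dimethoxybenzaldehyde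
Conditions: 10 (1 equiv), 14 (1.3 equiv), Cs2CO3 (2 equiv), NMP, 120 °C, argon
Reagents that add atoms: none
Why: A second nucleophilic aromatic substitution ortho to the formyl group, a standard entry to crowded diaryl ethers that needs no metal insertion between two ortho substituents; the cesium phenoxide in a dipolar aprotic solvent offsets the bay-region hindrance at the C1 oxygen, and fluoride leaves much faster than the aryloxide already in place.

Step 10
Reactants: 15 2-{[3-(benzyloxy)-7,9-dimethoxydibenzo[b,d]furan-1-yl]oxy}-6-(3,5-dimethoxyphenoxy)-3,5-dimethoxybenzaldehyde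
Product: 17 2-{[3-(benzyloxy)-7,9-dimethoxydibenzo[b,d]furan-1-yl]oxy}-6-(3,5-dimethoxyphenoxy)-3,5-dimethoxyphenol, via aryl formate 16 (not isolated)
Conditions: mCPBA (1.3 equiv), CH2Cl2, 0 °C to rt; aq NaHCO3 wash; then K2CO3 (0.2 equiv), MeOH, rt
Reagents that add atoms: meta-chloroperoxybenzoic acid, OOC(=O)c1cccc(Cl)c1
Why: Baeyer–Villiger (Dakin-type) oxidation in which the aryl group with two ortho oxygen donors migrates in preference to hydride, and mild methanolysis of the formate frees the a6 hydroxyl without touching benzyl, methyl or diaryl ethers.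

Step 11
Reactants: 17 2-{[3-(benzyloxy)-7,9-dimethoxydibenzo[b,d]furan-1-yl]oxy}-6-(3,5-dimethoxyphenoxy)-3,5-dimethoxyphenol
Product: 18 1-[2-hydroxy-3-(3,5-dimethoxyphenoxy)-4,6-dimethoxyphenoxy]-7,9-dimethoxydibenzo[b,d]furan-3-ol (hexamethyl bisphenol, ring B half open)
Conditions: H2 (1 atm), Pd/C (10 wt %), EtOAc–MeOH, rt
Reagents that add atoms: none
Why: Catalytic hydrogenolysis cleaves only the benzylic C–O bond, so the C3 hydroxyl is freed while methyl and diaryl ethers stay.

Step 12
Reactants: 18 1-[2-hydroxy-3-(3,5-dimethoxyphenoxy)-4,6-dimethoxyphenoxy]-7,9-dimethoxydibenzo[b,d]furan-3-ol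
Product: 19 hexamethyl ether of the target with the C3 hydroxyl free (ring B closed through a5–O–C1 and a6–O–C2; OMe at a2, a4, C7, C9 and on both meta positions of ring E)
Conditions: undivided cell, boron-doped diamond anode, Pt cathode, Bu4NPF6 (0.1 M), HFIP, 5 mM in 18, constant current 1–2 mA cm−2, 2.0–2.2 F mol−1, rt, argon
Reagents that add atoms: none
Why: Proposed new method: the anode should first oxidise the ring C phenol, whose C3 oxygen is conjugated through C9b with donor-rich ring D, rather than the ring A phenol, whose two methoxy groups are meta to the a6 hydroxyl, and the phenoxonium ion formed by loss of two electrons and a proton (or the phenoxyl radical, if each phenol loses one electron) carries charge or spin at C2, C4 and C9b. The a6 oxygen bonds to C2, loss of the C2 proton rearomatises ring C, and the two protons are reduced to H2 at the cathode, so no chemical oxidant is needed. The closest known reaction types are anodic dehydrogenative phenol couplings in HFIP, capture of anodically formed phenoxonium ions by tethered oxygen nucleophiles and oxidative cyclisation of 2-aryloxyphenols to dibenzodioxins, but an anodic aryl C–H to aryl ether closure of a dioxin on such a polyoxygenated substrate has not been shown. Ring B closes in a six-membered mode, formally 6-endo-trig on the C1=C2 bond of the ring C cation, and no stereocentre is formed. The step needs site selectivity among C2, C4 and C9b: the a5–O–C1 tether keeps C4 out of reach, and addition at C9b, also six-membered, gives a non-aromatic dienone that cannot lose a proton and should reopen in acidic HFIP, so only the C2 closure is irreversible. It also needs chemoselectivity against coupling between molecules at C4 or a3 and against further oxidation of 19, which high dilution, the hydrogen-bonding solvent, low current density and a charge limit near 2 F mol−1 are meant to secure.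

Step 13
Reactants: 19 hexamethyl ether of the target with the C3 hydroxyl free
Product: 20 target CNP0256302.0 (heptaphenol)
Conditions: BBr3 (12 equiv), CH2Cl2, −78 °C to rt; then H2O, 0 °C, argon
Reagents that add atoms: none
Why: Lewis acid mediated cleavage of aryl methyl ethers (boron complexation, then bromide attack on methyl) removes all six methyl groups, whereas the diaryl ether, dioxin and furan C–O bonds offer no sp3 carbon to bromide and survive.

Compound list
1 | phloroglucinol | Oc1cc(O)cc(O)c1 | starting material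
2 | 5-(benzyloxy)benzene-1,3-diol | Oc1cc(O)cc(OCc2ccccc2)c1 | intermediate
3 | 1-(benzyloxy)-3,5-bis(methoxymethoxy)benzene | COCOc1cc(OCOC)cc(OCc2ccccc2)c1 | intermediate
4 | 1-fluoro-3,5-dimethoxybenzene | COc1cc(F)cc(OC)c1 | starting material
5 | 2-bromo-1-fluoro-3,5-dimethoxybenzene | COc1cc(F)c(Br)c(OC)c1 | intermediate
6 | [4-(benzyloxy)-2,6-bis(methoxymethoxy)phenyl]lithium | [Li]c1c(OCOC)cc(OCc2ccccc2)cc1OCOC | intermediate
7 | [4-(benzyloxy)-2,6-bis(methoxymethoxy)phenyl]zinc chloride | Cl[Zn]c1c(OCOC)cc(OCc2ccccc2)cc1OCOC | intermediate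
8 | 4-(benzyloxy)-2'-fluoro-4',6'-dimethoxy-2,6-bis(methoxymethoxy)-1,1'-biphenyl | COCOc1cc(OCc2ccccc2)cc(OCOC)c1-c1c(F)cc(OC)cc1OC | intermediate
9 | 4-(benzyloxy)-2'-fluoro-4',6'-dimethoxy-[1,1'-biphenyl]-2,6-diol | Oc1cc(OCc2ccccc2)cc(O)c1-c1c(F)cc(OC)cc1OC | intermediate
10 | 3-(benzyloxy)-7,9-dimethoxydibenzo[b,d]furan-1-ol | Oc1cc(OCc2ccccc2)cc2oc3cc(OC)cc(OC)c3c12 | intermediate
11 | 3,5-dimethoxybenzaldehyde | COc1cc(C=O)cc(OC)c1 | starting material
12 | 2,6-difluoro-3,5-dimethoxybenzaldehyde | COc1cc(OC)c(F)c(C=O)c1F | intermediate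
13 | 3,5-dimethoxyphenol | COc1cc(O)cc(OC)c1 | starting material
14 | 2-(3,5-dimethoxyphenoxy)-6-fluoro-3,5-dimethoxybenzaldehyde | COc1cc(OC)cc(Oc2c(OC)cc(OC)c(F)c2C=O)c1 | intermediate
15 | 2-{[3-(benzyloxy)-7,9-dimethoxydibenzo[b,d]furan-1-yl]oxy}-6-(3,5-dimethoxyphenoxy)-3,5-dimethoxybenzaldehyde | COc1cc(OC)cc(Oc2c(OC)cc(OC)c(Oc3cc(OCc4ccccc4)cc4oc5cc(OC)cc(OC)c5c34)c2C=O)c1 | intermediate
16 | 2-{[3-(benzyloxy)-7,9-dimethoxydibenzo[b,d]furan-1-yl]oxy}-6-(3,5-dimethoxyphenoxy)-3,5-dimethoxyphenyl formate | COc1cc(OC)cc(Oc2c(OC)cc(OC)c(Oc3cc(OCc4ccccc4)cc4oc5cc(OC)cc(OC)c5c34)c2OC=O)c1 | intermediate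
17 | 2-{[3-(benzyloxy)-7,9-dimethoxydibenzo[b,d]furan-1-yl]oxy}-6-(3,5-dimethoxyphenoxy)-3,5-dimethoxyphenol | COc1cc(OC)cc(Oc2c(OC)cc(OC)c(Oc3cc(OCc4ccccc4)cc4oc5cc(OC)cc(OC)c5c34)c2O)c1 | intermediate
18 | 1-[2-hydroxy-3-(3,5-dimethoxyphenoxy)-4,6-dimethoxyphenoxy]-7,9-dimethoxydibenzo[b,d]furan-3-ol | COc1cc(OC)cc(Oc2c(OC)cc(OC)c(Oc3cc(O)cc4oc5cc(OC)cc(OC)c5c34)c2O)c1 | intermediate
19 | hexamethyl ether of the target, C3 hydroxyl free, ring B closed | COc1cc(OC)cc(Oc2c(OC)cc(OC)c3c2Oc2c(O)cc4oc5cc(OC)cc(OC)c5c4c2O3)c1 | intermediate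
20 | CNP0256302.0 | Oc1cc(O)cc(Oc2c(O)cc(O)c3c2Oc2c(O)cc4oc5cc(O)cc(O)c5c4c2O3)c1 | target

Total step count: 13. Longest linear sequence: 10 steps (1, 2, 4, 5, 6, 9, 10, 11, 12, 13).

Steps most likely to fail

1. Step 12.
   - Risk: electron transfer may start on ring A rather than ring C, so that a3 is oxygenated or coupled between molecules. The closed product is easier to oxidise than its precursor and may be consumed as it forms.
   - Fallback (known chemistry, sets out from 10, comes back at 19): C2 receives a bromine before the ether is made, and ring B is closed by copper catalysis in place of oxidation. Amine-catalysed ortho-bromination of 10 (NBS, iPr2NH cat., CH2Cl2, 0 °C) should give the 2-bromodibenzofuranol F1, since C2 is the only carbon ortho to the C1 hydroxyl. Fluoride displacement on 14 (Cs2CO3, NMP, 120 °C) would give the bromo aldehyde F2. Baeyer–Villiger oxidation with mCPBA leads through the bromo formate F3, and after methanolysis to the bromo phenol F4. An intramolecular Ullmann etherification with monovalent copper (CuI, N,N-dimethylglycine, Cs2CO3, dioxane, 110 °C) joins the a6 oxygen to C2 and gives the dioxin benzyl ether F5. Hydrogenolysis (H2, Pd/C) then returns to 19.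

2. Step 9.
   - Risk: addition of the hindered C1 phenoxide to a C–F carbon that has methoxy groups ortho and para may be slow, so that aryloxide exchange at a1 or thermal demethylation overtakes it.
   - Fallback (sets out from 11, comes back at 15): the bond is made by copper catalysis on a bromide, where the ortho formyl group assists insertion. Double bromination of 11 (NBS, 2.2 equiv, MeCN) gives 2,6-dibromo-3,5-dimethoxybenzaldehyde F6. One Ullmann etherification with 13 (CuI, N,N-dimethylglycine, Cs2CO3, dioxane, 90 °C) gives the bromo monoether aldehyde F7. A second one with 10 at 110 °C gives 15.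

3. Step 4.
   - Risk: transmetalation and reductive elimination toward the tetra-ortho-substituted biaryl may be slow, leaving protodemetalation of the arylzinc and homocoupling to dominate.
   - Fallback (sets out from 3, comes back at 10): the coupling is relieved of one ortho substituent, and the furan oxygen bond is made by C–H functionalisation. Arylzinc 7, made from 3 as before, is coupled with commercial 1-bromo-2,4-dimethoxybenzene (COc1ccc(Br)c(OC)c1) to give the tri-ortho biaryl F8. HCl in MeOH gives the biaryl diol F9. The known phenol-directed C–H activation and C–O cyclisation of 2-arylphenols on divalent palladium (Pd(OAc)2, 3-nitropyridine, tert-butyl peroxybenzoate, C6F6–DMI, 90 °C) closes at the only free ortho carbon of ring D to give 10.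

Further compounds
F1 | step 12 | 3-(benzyloxy)-2-bromo-7,9-dimethoxydibenzo[b,d]furan-1-ol | Oc1c(Br)c(OCc2ccccc2)cc2oc3cc(OC)cc(OC)c3c12
F2 | step 12 | 2-{[3-(benzyloxy)-2-bromo-7,9-dimethoxydibenzo[b,d]furan-1-yl]oxy}-6-(3,5-dimethoxyphenoxy)-3,5-dimethoxybenzaldehyde | COc1cc(OC)cc(Oc2c(OC)cc(OC)c(Oc3c(Br)c(OCc4ccccc4)cc4oc5cc(OC)cc(OC)c5c34)c2C=O)c1
F3 | step 12 | 2-{[3-(benzyloxy)-2-bromo-7,9-dimethoxydibenzo[b,d]furan-1-yl]oxy}-6-(3,5-dimethoxyphenoxy)-3,5-dimethoxyphenyl formate | COc1cc(OC)cc(Oc2c(OC)cc(OC)c(Oc3c(Br)c(OCc4ccccc4)cc4oc5cc(OC)cc(OC)c5c34)c2OC=O)c1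
F4 | step 12 | 2-{[3-(benzyloxy)-2-bromo-7,9-dimethoxydibenzo[b,d]furan-1-yl]oxy}-6-(3,5-dimethoxyphenoxy)-3,5-dimethoxyphenol | COc1cc(OC)cc(Oc2c(OC)cc(OC)c(Oc3c(Br)c(OCc4ccccc4)cc4oc5cc(OC)cc(OC)c5c34)c2O)c1
F5 | step 12 | C3 benzyl ether of 19 (ring B closed) | COc1cc(OC)cc(Oc2c(OC)cc(OC)c3c2Oc2c(OCc4ccccc4)cc4oc5cc(OC)cc(OC)c5c4c2O3)c1
F6 | step 9 | 2,6-dibromo-3,5-dimethoxybenzaldehyde | COc1cc(OC)c(Br)c(C=O)c1Br
F7 | step 9 | 2-bromo-6-(3,5-dimethoxyphenoxy)-3,5-dimethoxybenzaldehyde | COc1cc(OC)cc(Oc2c(OC)cc(OC)c(Br)c2C=O)c1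
F8 | step 4 | 4-(benzyloxy)-2',4'-dimethoxy-2,6-bis(methoxymethoxy)-1,1'-biphenyl | COCOc1cc(OCc2ccccc2)cc(OCOC)c1-c1ccc(OC)cc1OC
F9 | step 4 | 4-(benzyloxy)-2',4'-dimethoxy-[1,1'-biphenyl]-2,6-diol | Oc1cc(OCc2ccccc2)cc(O)c1-c1ccc(OC)cc1OC
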